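Friday's run is the very flask asked about, followed up to 10.0 h.

| flask | substrate | reagent | scavenger | remark | time |
|---|---|---|---|---|---|
| Friday's | 0.10 M | 4 equiv | 0.30 equiv | the very flask that is asked about, followed so far |  |
| flask | 0.10 M | 4.00 equiv | 0.300 equiv |  | 25 h |

Friday's run (percent of the substrate charged)

| time / h | substrate / % | single product / % |
|---|---|---|
| 1.33 | 55.9 | 41.2 |
| 3.00 | 32.5 | 65.3 |
| 4.00 | 24.9 | 70.7 |
| 6.00 | 12.8 | 79.6 |
| 8.00 | 8.5 | 79.2 |
| 10.0 | 5.6 | 80.2 |

(standard deviation of a reading: 1 percentage point)

1. part of the substrate that has reacted at 25 h
2. share of the unused reagent that is free and not bound as idle adduct, at 25 h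

- the earlier runs do not show how much of reagent is bound; that part of a forecast is a guess

In that flask I watch two rates: single product forming from substrate, and single product being lost onward. Divide the second by the first and time drops out. If both steps take free reagent to the same power, the reagent drops out too, bound or not. Write x for the substrate left and m for the single product, both as fractions of the charge, and s for the ratio of the two rate constants, the selectivity factor. Then m = (x^s − x)/(1 − s). Try values of s until this returns your last reading within its scatter, and you read s = 0.0790.

The forecast puts the reacted part c at 98.8 % (96.5 % to 99.8 %) and the free share fr at 72 % (45 % to 93 %), adding: “The free share is a guess.” My ratio gives neither number, but at the forecast's c my own reckoning leaves 75.3 % single product.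

The flask gives c = 99.4 %, inside the forecast's range, and fr = 42.2 %, just below the forecast's.

    substrate + reagent → single product + released group (k = 1.20 /M/h)
    reagent + single product → bis adduct + released group (k = 0.0940 /M/h)
    reagent + bis adduct → triple product + released group (k = 2.80 /M/h)
    reagent + triple product → tetra adduct + released group (k = 1.70 /M/h)
    reagent + released group ⇌ idle adduct, settled at all times (K = 84.0 /M)
    scavenger + released group → scavenged by-product (k = 6.60 /M/h)

Put this flask's 0.626 % substrate into the rule and you get 72.0 % single product; the flask holds 72.2 %. The neighbour flask, with the same equivalents but 0.025 M substrate, reaches c = 87.4 % and keeps 12.6 % substrate. The same s gives 78.5 % single product there, and that flask holds 78.6 %.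

The data are simulated with made-up constants, noise included.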